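**Retrosynthetic overview**
1. The CH2 bridge is cut first: target ⇒ acetylfilicinic acid (ring A) + 3-methylphlorobutyrophenone (ring B) + one C1 unit, joined through the ortho-quinone methide of ring B.
2. Ring A ⇒ Claisen closure of chain carbon 6 onto ester carbon 1 (the closure used by phloroglucinol-forming polyketide synthases) of methyl 2,2-dimethyl-3,5,7-trioxooctanoate ⇒ acetylacetone dianion + dimethyl 2,2-dimethylmalonate. The gem-dimethyl group is carried in, so the ring forms already dearomatized.
3. Ring B ⇒ the same carbon 6 → carbon 1 Claisen closure of methyl 2-methyl-3,5,7-trioxodecanoate ⇒ tetraketide pyrone ⇒ dianion of 4-hydroxy-3,6-dimethyl-2H-pyran-2-one + methyl butanoate.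
4. Order: ring A and ring B are each made in one flask, in parallel, and the bridge is formed last.

Assumption: the target has no stereocentre (it is achiral and drawn as one of several enol tautomers), so no enantioselective step is needed and every compound is written as one tautomer.

**Route**

Step 1
Reactants: 1 acetylacetone (pentane-2,4-dione); 2 dimethyl 2,2-dimethylmalonate
Product: 4 acetylfilicinic acid (2-acetyl-3,5-dihydroxy-4,4-dimethylcyclohexa-2,5-dien-1-one), via methyl 2,2-dimethyl-3,5,7-trioxooctanoate 3 (not isolated)
Conditions: 1 (2.1 equiv), LiN(i-Pr)2 (4.2 equiv), THF, −78 → 0 °C; 2 (1.0 equiv), 0 → 20 °C; then MeOH, 65 °C; 2 M HCl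
Reagents that add atoms: none
Why: Proposed new method: the terminal carbanion of the acetylacetone dianion acylates one ester of 2, which has no acidic hydrogen and so cannot quench the dianion (the second equivalent of dianion takes the acidic proton of 3), and the 3,5,7-trioxo ester 3 then closes by Claisen condensation of carbon 6 onto ester carbon 1 under the lithium methoxide present, the quaternary carbon 2 blocking the competing aldol mode and giving the ring directly in the filicinic acid form; the closest known reactions are the acylation of β-diketone dianions with esters and the base-mediated Claisen cyclization of 3,5,7-triketo esters to acylphloroglucinols; no stereocentre is formed.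

Step 2
Reactants: 5 4-hydroxy-3,6-dimethyl-2H-pyran-2-one; 6 methyl butanoate
Product: 9 1-(2,4,6-trihydroxy-3-methylphenyl)butan-1-one, via 4-hydroxy-3-methyl-6-(2-oxopentyl)-2H-pyran-2-one 7 (not isolated), via methyl 2-methyl-3,5,7-trioxodecanoate 8 (not isolated)
Conditions: 5 (2.1 equiv), LiN(i-Pr)2 (4.3 equiv), THF–DMPU, −78 → −20 °C; 6 (1.0 equiv), −20 → 20 °C; then MeOH, Mg(OMe)2 (8 equiv), 65 °C; 2 M HCl
Reagents that add atoms: none
Why: Claisen acylation of the pyrone dianion at its 6-methyl carbon (the second equivalent of dianion serves as base for the acidic product) gives tetraketide lactone 7, which Mg(OMe)2 opens to the magnesium chelate of triketo ester 8 and closes by biomimetic Claisen condensation of carbon 6 onto carbon 1 (the known magnesium methoxide pyrone-to-acylphloroglucinol cyclization), the 2-methyl group making the competing aldol mode non-aromatizable; the labile centre of 8 is lost on aromatization.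

Step 3
Reactants: 9 1-(2,4,6-trihydroxy-3-methylphenyl)butan-1-one; 4 acetylfilicinic acid
Product: 12 2-acetyl-4-[(3-butanoyl-2,4,6-trihydroxy-5-methylphenyl)methyl]-3,5-dihydroxy-6,6-dimethylcyclohexa-2,4-dien-1-one (CID25096977), via Mannich base 10 (not isolated), via ortho-quinone methide 11 (not isolated)
Conditions: 9 (1.0 equiv), CH2(NMe2)2 (1.0 equiv), 1,4-dioxane, 20 °C; then 4 (1.2 equiv), 80 °C; 1 M HCl wash
Reagents that add atoms: bis(dimethylamino)methane, CN(C)CN(C)C
Why: Mannich aminomethylation of the only free ring position of 9, thermal loss of dimethylamine to ortho-quinone methide 11, and Michael addition of the single nucleophilic ring carbon of 4 (as its enol) with rearomatization of ring B as driving force; no stereocentre is formed.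

**Compound list**
1 | acetylacetone (pentane-2,4-dione; achiral) | CC(=O)CC(C)=O | starting material
2 | dimethyl 2,2-dimethylmalonate (dimethyl 2,2-dimethylpropanedioate; achiral) | COC(=O)C(C)(C)C(=O)OC | starting material
3 | methyl 2,2-dimethyl-3,5,7-trioxooctanoate (open-chain tetraketide ester; achiral; formed in the flask) | COC(=O)C(C)(C)C(=O)CC(=O)CC(C)=O | intermediate
4 | acetylfilicinic acid, 2-acetyl-3,5-dihydroxy-4,4-dimethylcyclohexa-2,5-dien-1-one (ring A; achiral) | CC(=O)C1=C(O)C(C)(C)C(O)=CC1=O | intermediate
5 | 4-hydroxy-3,6-dimethyl-2H-pyran-2-one (C-methyl homologue of triacetic acid lactone; achiral) | CC1=CC(O)=C(C)C(=O)O1 | starting material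
6 | methyl butanoate (achiral) | CCCC(=O)OC | starting material
7 | 4-hydroxy-3-methyl-6-(2-oxopentyl)-2H-pyran-2-one (tetraketide lactone; achiral; formed in the flask) | CCCC(=O)CC1=CC(O)=C(C)C(=O)O1 | intermediate
8 | methyl 2-methyl-3,5,7-trioxodecanoate (racemic, carbon 2 epimerizable; formed in the flask) | CCCC(=O)CC(=O)CC(=O)C(C)C(=O)OC | intermediate
9 | 1-(2,4,6-trihydroxy-3-methylphenyl)butan-1-one (ring B; achiral) | CCCC(=O)c1c(O)cc(O)c(C)c1O | intermediate
10 | 1-{3-[(dimethylamino)methyl]-2,4,6-trihydroxy-5-methylphenyl}butan-1-one (Mannich base; achiral; formed in the flask) | CCCC(=O)c1c(O)c(C)c(O)c(CN(C)C)c1O | intermediate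
11 | 2-butanoyl-3,5-dihydroxy-4-methyl-6-methylidenecyclohexa-2,4-dien-1-one (ortho-quinone methide; achiral; formed in the flask) | CCCC(=O)C1=C(O)C(C)=C(O)C(=C)C1=O | intermediate
12 | 2-acetyl-4-[(3-butanoyl-2,4,6-trihydroxy-5-methylphenyl)methyl]-3,5-dihydroxy-6,6-dimethylcyclohexa-2,4-dien-1-one (CID25096977; achiral) | CCCC(=O)c1c(O)c(C)c(O)c(CC2=C(O)C(C)(C)C(=O)C(C(C)=O)=C2O)c1O | target

**Totals**
Total step count: 3. Longest linear sequence: 2 (step 1 or step 2, then step 3).

**Steps most likely to fail**

Step 1 (highest risk). The hindered ester of 2 may acylate slowly, and the open-chain ester 3 may not close cleanly in the same flask. The fallback sets out from 1 and comes back to the route at 4. Acetylacetone is silylated twice (Me3SiCl, NEt3; then LiN(i-Pr)2, Me3SiCl) to (3Z)-2,4-bis(trimethylsilyloxy)penta-1,3-diene F1. F1 is acylated at its terminal carbon by 2,2-dimethylmalonyl dichloride (Me3SiOTf cat., CH2Cl2, −78 → 20 °C; Mukaiyama-type acylation without strong base), and the second acid chloride is captured by the enol oxygen to give the isolable lactone 3,3-dimethyl-6-(2-oxopropyl)-2H-pyran-2,4(3H)-dione F2. Mg(OMe)2 in MeOH at 65 °C then opens F2 to the triketo ester 3 and closes it by the same carbon 6 → carbon 1 Claisen condensation to 4.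

Step 3 (second). The risks are exchange of the methylene bridge giving the two symmetrical dimers, and sluggish formation of 11. The fallback sets out from 4 (with 9 as partner) and comes back at 12, with the roles of the rings exchanged. Compound 4 is aminomethylated with CH2(NMe2)2 in CH2Cl2 at 0 °C to the crystalline betaine 2-acetyl-6-[(dimethylamino)methyl]-3,5-dihydroxy-4,4-dimethylcyclohexa-2,5-dien-1-one F4, which is isolated free of 4. Stirred with 9 in MeOH at 20–40 °C, it loses dimethylamine to the exocyclic enone of ring A, which alkylates the one free position of 9 (Friedel–Crafts-type Michael addition) to give 12 at lower temperature and without an ortho-quinone methide.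

Step 2 (third). The pyrone dianion may deprotonate methyl butanoate instead of being acylated, and the lithium salts and excess 5 carried into the magnesium stage may disturb the cyclization. The fallback sets out from 5 and comes back at 9. The dianion of 5 (1 equiv; LiN(i-Pr)2 2.1 equiv) is added to butanal in an aldol addition, which gives no acidic product and so runs at 1:1 stoichiometry, to give racemic 4-hydroxy-6-(2-hydroxypentyl)-3-methyl-2H-pyran-2-one F3. Jones oxidation (CrO3, H2SO4, acetone) of the secondary alcohol gives 7, which is isolated and crystallized. Pure 7 is then cyclized with Mg(OMe)2 in MeOH at 65 °C through 8 to 9.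

**Further compounds**
F1 | step 1 | (3Z)-2,4-bis(trimethylsilyloxy)penta-1,3-diene | C=C(O[Si](C)(C)C)/C=C(/C)O[Si](C)(C)C
F2 | step 1 | 3,3-dimethyl-6-(2-oxopropyl)-2H-pyran-2,4(3H)-dione | CC(=O)CC1=CC(=O)C(C)(C)C(=O)O1
F3 | step 2 | 4-hydroxy-6-(2-hydroxypentyl)-3-methyl-2H-pyran-2-one (racemic) | CCCC(O)CC1=CC(O)=C(C)C(=O)O1
F4 | step 3 | 2-acetyl-6-[(dimethylamino)methyl]-3,5-dihydroxy-4,4-dimethylcyclohexa-2,5-dien-1-one | CC(=O)C1=C(O)C(C)(C)C(O)=C(CN(C)C)C1=O
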